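## Retrosynthetic overview

1. Ring A is the anhydride bearing CH2OH and ring B the one bearing the 2-oxohexyl chain; the only operation after ring formation is removal of a benzyl group from the ring A CH2OH.
2. Rings A and B are disconnected together and formed last, in one flask: each ring C=C is an alkyne of a 1,5-diyne and all four C=O carbons are CO2 (nickel-catalysed double carboxylation). No ring is carried through the route.
3. The diyne's ring B arm (2-oxohexyl, masked as a dioxolane) comes from a terminal alkyne and 1,2-epoxyhexane; its ring A arm comes from an aldehyde by Corey–Fuchs homologation with capture of the acetylide by BnOCH2Cl.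
4. The single stereocentre is set in the first step by rhodium-catalysed asymmetric conjugate alkynylation of (E)-oct-2-enal.
5. The usual assembly (organocuprate/acetylenedicarboxylate chemistry or alkylation of preformed anhydride units) is deliberately not used.

Assumption: (R)-DTBM-SEGPHOS is taken to deliver the (S)-aldehyde in step 1; if the first run gives the antipode, (S)-DTBM-SEGPHOS is used and nothing else changes.

## Route

Step 1
Reactants: 1 (E)-oct-2-enal; 2 ethynyltriisopropylsilane
Product: 3 (S)-3-[(triisopropylsilyl)ethynyl]octanal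
Conditions: [Rh(OAc)(C2H4)2]2 (2.5 mol%), (R)-DTBM-SEGPHOS (6 mol%), MeOH, 40 °C
Reagents that add atoms: none
Why: Rhodium-catalysed asymmetric conjugate alkynylation, in which an alkynyl complex of monovalent rhodium inserts the enal 1,4 and MeOH protonates the rhodium enolate; the bulky silyl group and ligand suppress alkyne dimerisation, and the ligand-controlled face of insertion sets C3 as (S), the only stereocentre of the target.

Step 2
Reactants: 3 (S)-3-[(triisopropylsilyl)ethynyl]octanal
Product: 4 (S)-1,1-dibromo-4-[(triisopropylsilyl)ethynyl]non-1-ene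
Conditions: CBr4, PPh3, Zn dust, CH2Cl2, rt
Reagents that add atoms: carbon tetrabromide, BrC(Br)(Br)Br
Why: First stage of the Corey–Fuchs reaction (Wittig-type dibromo-olefination with Ph3P=CBr2) under neutral conditions; the stereocentre is β to the aldehyde and cannot epimerise.

Step 3
Reactants: 4 (S)-1,1-dibromo-4-[(triisopropylsilyl)ethynyl]non-1-ene
Product: 6 (S)-1-(benzyloxy)-5-[(triisopropylsilyl)ethynyl]dec-2-yne, via lithium acetylide 5 (not isolated)
Conditions: n-BuLi (2.1 equiv), THF, −78 °C to 0 °C; then BnOCH2Cl, −78 °C to rt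
Reagents that add atoms: benzyl chloromethyl ether, ClCOCc1ccccc1
Why: Second stage of the Corey–Fuchs reaction (Br/Li exchange, Fritsch–Buttenberg–Wiechell rearrangement, deprotonation) gives the lithium acetylide, which is alkylated in the same flask by the highly reactive α-chloro ether, so the future ring A CH2O carbon arrives already protected.

Step 4
Reactants: 6 (S)-1-(benzyloxy)-5-[(triisopropylsilyl)ethynyl]dec-2-yne
Product: 7 (S)-1-(benzyloxy)-5-ethynyldec-2-yne
Conditions: Bu4NF, THF, 0 °C to rt
Reagents that add atoms: none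
Why: Fluoride-induced protodesilylation of the alkynylsilane, to which the benzyl ether, the internal alkyne and the propargylic stereocentre are inert.

Step 5
Reactants: 7 (S)-1-(benzyloxy)-5-ethynyldec-2-yne; 8 2-butyloxirane (racemic 1,2-epoxyhexane)
Product: 10 (9S)-13-(benzyloxy)-9-pentyltrideca-7,11-diyn-5-ol (both C5 epimers), via lithium acetylide 9 (not isolated)
Conditions: n-BuLi (1.05 equiv), THF, −78 °C; BF3·OEt2; then 8, −78 °C
Reagents that add atoms: none
Why: Yamaguchi-type BF3-promoted opening of the epoxide by the lithium acetylide at its unsubstituted carbon (SN2); the carbinol centre forms as a mixture, which is irrelevant because it is oxidised in step 6.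

Step 6
Reactants: 10 (9S)-13-(benzyloxy)-9-pentyltrideca-7,11-diyn-5-ol
Product: 11 (S)-13-(benzyloxy)-9-pentyltrideca-7,11-diyn-5-one
Conditions: Dess–Martin periodinane, CH2Cl2, 0 °C to rt; used crude
Reagents that add atoms: none
Why: Dess–Martin oxidation is non-basic and fast, so the β,γ-alkynyl ketone is obtained without isomerisation to the allenyl ketone.

Step 7
Reactants: 11 (S)-13-(benzyloxy)-9-pentyltrideca-7,11-diyn-5-one
Product: 12 2-[(S)-8-(benzyloxy)-4-pentylocta-2,6-diyn-1-yl]-2-butyl-1,3-dioxolane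
Conditions: (TMSOCH2)2, TMSOTf (5 mol%), CH2Cl2, −78 °C to −20 °C; pyridine quench
Reagents that add atoms: 1,2-bis(trimethylsilyloxy)ethane, C[Si](C)(C)OCCO[Si](C)(C)C
Why: Noyori ketalisation is aprotic and works at low temperature, conditions known to ketalise β,γ-unsaturated ketones without migration of the unsaturation; the dioxolane stops enolisation of the ynone and keeps the ketone away from nickel and zinc in step 8.

Step 8
Reactants: 12 2-[(S)-8-(benzyloxy)-4-pentylocta-2,6-diyn-1-yl]-2-butyl-1,3-dioxolane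
Product: 15 3-[(S)-1-{4-[(benzyloxy)methyl]-2,5-dioxo-2,5-dihydrofuran-3-yl}heptan-2-yl]-4-(2-oxohexyl)furan-2,5-dione, via magnesium tetracarboxylate 13 (not isolated), via ketal bis-anhydride 14 (not isolated)
Conditions: Ni(acac)2(bpy) (20 mol%), Zn powder (6 equiv), MgBr2 (6 equiv), 4 Å MS, CO2 (1 atm), DMF, rt to 40 °C; then 3 M HCl, THF, rt
Reagents that add atoms: carbon dioxide, O=C=O; water, O
Why: Proposed new method: twofold one-flask use of the nickel-catalysed reductive double carboxylation of internal alkynes with CO2 (closest known reaction type: Ni(acac)2(bpy)/Zn/MgBr2 conversion of simple dialkyl and aryl alkynes into maleic anhydrides), in which zerovalent nickel couples each C≡C with CO2 by oxidative cyclisation to an oxanickelacyclopentenone, Zn and MgBr2 reduce and open it to a vinylnickel carboxylate that inserts a second CO2 syn, and acidification closes each cis-diacid to its anhydride (rings A and B together) while the aqueous HCl also hydrolyses the dioxolane; regiochemistry is irrelevant because both alkyne carbons are carboxylated, alkyne–alkyne coupling of a 1,5-diyne would need a cyclobutane-fused nickelacycle and is disfavoured, and the sp3 stereocentre is not acidic under these conditions.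

Step 9
Reactants: 15 3-[(S)-1-{4-[(benzyloxy)methyl]-2,5-dioxo-2,5-dihydrofuran-3-yl}heptan-2-yl]-4-(2-oxohexyl)furan-2,5-dione
Product: 17 3-[(S)-1-[4-(hydroxymethyl)-2,5-dioxo-2,5-dihydrofuran-3-yl]heptan-2-yl]-4-(2-oxohexyl)furan-2,5-dione (CNP0537712.1), via dichloroboryl ether 16 (not isolated)
Conditions: BCl3, C6HMe5, CH2Cl2, −78 °C; then H2O, 0 °C
Reagents that add atoms: none
Why: Lewis-acid debenzylation with pentamethylbenzene as cation scavenger cleaves only the benzyl C–O bond (the other CH2 sits on an electron-poor alkene and cannot ionise) under anhydrous conditions that anhydrides tolerate, and the brief aqueous quench hydrolyses the B–O bond without exposing the free hydroxymethyl anhydride to prolonged aqueous acid.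

## Compound list

1 | (E)-oct-2-enal | CCCCC/C=C/C=O | starting material
2 | ethynyltriisopropylsilane | C#C[Si](C(C)C)(C(C)C)C(C)C | starting material
3 | (S)-3-[(triisopropylsilyl)ethynyl]octanal | CCCCC[C@@H](CC=O)C#C[Si](C(C)C)(C(C)C)C(C)C | intermediate
4 | (S)-1,1-dibromo-4-[(triisopropylsilyl)ethynyl]non-1-ene | CCCCC[C@@H](CC=C(Br)Br)C#C[Si](C(C)C)(C(C)C)C(C)C | intermediate
5 | lithium (S)-4-[(triisopropylsilyl)ethynyl]non-1-yn-1-ide | CCCCC[C@@H](CC#C[Li])C#C[Si](C(C)C)(C(C)C)C(C)C | intermediate
6 | (S)-1-(benzyloxy)-5-[(triisopropylsilyl)ethynyl]dec-2-yne | CCCCC[C@@H](CC#CCOCc1ccccc1)C#C[Si](C(C)C)(C(C)C)C(C)C | intermediate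
7 | (S)-1-(benzyloxy)-5-ethynyldec-2-yne | CCCCC[C@@H](CC#CCOCc1ccccc1)C#C | intermediate
8 | 2-butyloxirane (racemic 1,2-epoxyhexane) | CCCCC1CO1 | starting material
9 | lithium (S)-3-[4-(benzyloxy)but-2-yn-1-yl]oct-1-yn-1-ide | CCCCC[C@@H](CC#CCOCc1ccccc1)C#C[Li] | intermediate
10 | (9S)-13-(benzyloxy)-9-pentyltrideca-7,11-diyn-5-ol (both C5 epimers) | CCCCC[C@@H](CC#CCOCc1ccccc1)C#CCC(O)CCCC | intermediate
11 | (S)-13-(benzyloxy)-9-pentyltrideca-7,11-diyn-5-one | CCCCC[C@@H](CC#CCOCc1ccccc1)C#CCC(=O)CCCC | intermediate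
12 | 2-[(S)-8-(benzyloxy)-4-pentylocta-2,6-diyn-1-yl]-2-butyl-1,3-dioxolane | CCCCC[C@@H](CC#CCOCc1ccccc1)C#CCC1(CCCC)OCCO1 | intermediate
13 | dimagnesium (2Z,6Z,5S)-1-(benzyloxy)-8-(2-butyl-1,3-dioxolan-2-yl)-5-pentylocta-2,6-diene-2,3,6,7-tetracarboxylate | CCCCC[C@@H](C/C(C(=O)[O-])=C(\COCc1ccccc1)C(=O)[O-])/C(C(=O)[O-])=C(\CC1(CCCC)OCCO1)C(=O)[O-].[Mg+2].[Mg+2] | intermediate
14 | 3-[(S)-1-{4-[(benzyloxy)methyl]-2,5-dioxo-2,5-dihydrofuran-3-yl}heptan-2-yl]-4-[(2-butyl-1,3-dioxolan-2-yl)methyl]furan-2,5-dione | CCCCC[C@@H](CC1=C(COCc2ccccc2)C(=O)OC1=O)C1=C(CC2(CCCC)OCCO2)C(=O)OC1=O | intermediate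
15 | 3-[(S)-1-{4-[(benzyloxy)methyl]-2,5-dioxo-2,5-dihydrofuran-3-yl}heptan-2-yl]-4-(2-oxohexyl)furan-2,5-dione | CCCCC[C@@H](CC1=C(COCc2ccccc2)C(=O)OC1=O)C1=C(CC(=O)CCCC)C(=O)OC1=O | intermediate
16 | 3-[(S)-1-{4-[(dichloroboryloxy)methyl]-2,5-dioxo-2,5-dihydrofuran-3-yl}heptan-2-yl]-4-(2-oxohexyl)furan-2,5-dione | CCCCC[C@@H](CC1=C(COB(Cl)Cl)C(=O)OC1=O)C1=C(CC(=O)CCCC)C(=O)OC1=O | intermediate
17 | 3-[(S)-1-[4-(hydroxymethyl)-2,5-dioxo-2,5-dihydrofuran-3-yl]heptan-2-yl]-4-(2-oxohexyl)furan-2,5-dione (CNP0537712.1) | CCCCC[C@@H](CC1=C(CO)C(=O)OC1=O)C1=C(CC(=O)CCCC)C(=O)OC1=O | target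

## Step count and risk

Total step count: 9. Longest linear sequence: 9 steps (the route is fully linear, 1 to 17).

Most likely to fail, in order:

Step 8 (twofold nickel/CO2 carboxylation). The reaction may stop at a mono-anhydride, or the diyne may be lost to nickel-mediated oligomerisation. The fallback sets out from 12 and comes back at 15. Both alkynes are bis(methoxycarbonylated) by oxidative carbonylation with divalent palladium (Pd(OCOCF3)2, an aryl α-diimine ligand, p-benzoquinone, CO 4 bar, MeOH/THF, rt). Syn addition gives the tetramethyl bis-maleate F1. Saponification (LiOH, THF/H2O, 50 °C) followed by 3 M HCl/THF hydrolyses the four esters and the dioxolane and closes both anhydrides, giving 15.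

Step 6 (β,γ-alkynyl ketone, which must also survive into step 7). Ynone 11 may isomerise to the allenyl ketone or cyclise to a furan before it is ketalised. The fallback sets out from 7 and comes back at 15, carrying the ketone as a 1,1-disubstituted alkene so that no ynone is ever made. Alkyne 7 is coupled with 2-(bromomethyl)hex-1-ene (CuI, K2CO3, NaI, DMF, rt) to the skipped enyne F2. The step 8 carboxylation then gives the 2-methylidenehexyl bis-anhydride F3. Ozonolysis (O3, CH2Cl2, −78 °C; Me2S) cleaves only the electron-rich 1,1-disubstituted alkene, leaving the electron-poor ring alkenes, and gives 15.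

Step 9 (BCl3 debenzylation on the bis-anhydride). BCl3 may attack the anhydrides or the keto side chain, or the freed alcohol may not survive the work-up. The fallback sets out from 12 and comes back at 17, removing the benzyl group before any ring exists. The benzyl ether of 12 is cleaved oxidatively (DDQ, 525 nm light, wet CH2Cl2, rt) to the propargylic alcohol F4. This is silylated (TBSCl, imidazole, DMF) to the tert-butyldimethylsilyl ether F5. The step 8 carboxylation of F5 with the same 3 M HCl/THF work-up closes both rings and removes the silyl ether and the dioxolane, giving 17 directly with no deprotection on the bis-anhydride.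

Further compounds
F1 | step 8 | tetramethyl (2Z,6Z,5S)-1-(benzyloxy)-8-(2-butyl-1,3-dioxolan-2-yl)-5-pentylocta-2,6-diene-2,3,6,7-tetracarboxylate | CCCCC[C@@H](C/C(C(=O)OC)=C(\COCc1ccccc1)C(=O)OC)/C(C(=O)OC)=C(\CC1(CCCC)OCCO1)C(=O)OC
F2 | step 6 | (S)-1-(benzyloxy)-5-(4-methylideneoct-1-yn-1-yl)dec-2-yne | CCCCC[C@@H](CC#CCOCc1ccccc1)C#CCC(=C)CCCC
F3 | step 6 | 3-[(S)-1-{4-[(benzyloxy)methyl]-2,5-dioxo-2,5-dihydrofuran-3-yl}heptan-2-yl]-4-(2-methylidenehexyl)furan-2,5-dione | CCCCC[C@@H](CC1=C(COCc2ccccc2)C(=O)OC1=O)C1=C(CC(=C)CCCC)C(=O)OC1=O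
F4 | step 9 | (S)-8-(2-butyl-1,3-dioxolan-2-yl)-5-pentylocta-2,6-diyn-1-ol | CCCCC[C@@H](CC#CCO)C#CCC1(CCCC)OCCO1
F5 | step 9 | tert-butyl{[(S)-8-(2-butyl-1,3-dioxolan-2-yl)-5-pentylocta-2,6-diyn-1-yl]oxy}dimethylsilane | CCCCC[C@@H](CC#CCO[Si](C)(C)C(C)(C)C)C#CCC1(CCCC)OCCO1
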